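**Retrosynthetic overview**
- The target: upper unit 2R,3S,4S (2,3-trans, 3,4-cis), lower unit 2S,3S (2,3-cis). Deprotection comes last.
- The upper C3–OH is traced back to a C3–CHO group (Baeyer–Villiger, retention). The C4(upper)–C6(lower) bond is then cut as the conjugate addition of a lower-unit C6 aryl radical to C4 of an upper-unit 2H-chromene-3-carbaldehyde (key step; it sets C4, then C3).
- The lower unit comes from the enantiomeric chromene-3-carbaldehyde: Baeyer–Villiger to the flavan-3-one, cis-selective hydride reduction, C6 iodination.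
- Both chromenes come from one salicylaldehyde and one cinnamaldehyde with antipodal prolinol catalysts. Rings A and B arrive intact from resorcinol and catechol; ring C of each unit is closed here (O1–C2, then C3–C4), before the units are joined.
- The two aldehydes come from resorcinol (formylation, 4-O-silylation) and catechol (benzylation, bromination, Heck reaction with acrolein dimethyl acetal).

Assumption: the (S)-diarylprolinol silyl ether is taken to give the (2R)-chromene (phenol attack on the β-carbon face opposite the CPh2OSiMe3 group); if the measured sense is the reverse, the two catalyst antipodes are exchanged between steps 6 and 7.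

**Route**

Step 1
Reactants: 1 catechol
Product: 2 1,2-bis(benzyloxy)benzene
Conditions: BnBr (2.2 equiv), K2CO3, DMF, 60 °C
Reagents that add atoms: benzyl bromide, BrCc1ccccc1
Why: Williamson etherification caps both catechol OH groups as benzyl ethers, which survive all later steps and leave together at the end by hydrogenolysis.

Step 2
Reactants: 2 1,2-bis(benzyloxy)benzene
Product: 3 4-bromo-1,2-bis(benzyloxy)benzene
Conditions: NBS (1.05 equiv), MeCN, 0 °C to rt
Reagents that add atoms: N-bromosuccinimide, O=C1CCC(=O)N1Br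
Why: Electrophilic aromatic bromination of the dialkoxybenzene goes para to one benzyloxy group and gives only the 4-bromide.

Step 3
Reactants: 3 4-bromo-1,2-bis(benzyloxy)benzene; 4 acrolein dimethyl acetal
Product: 6 (E)-3-[3,4-bis(benzyloxy)phenyl]prop-2-enal, via dimethyl acetal 5 (not isolated)
Conditions: Pd(OAc)2 (3 mol%), n-Bu4NOAc, K2CO3, KCl, DMF, 90 °C; then 2 M HCl, rt
Reagents that add atoms: water, O
Why: Heck reaction of the aryl bromide with acetal-masked acrolein (Cacchi conditions) gives the (E)-alkene by syn-insertion and syn-β-hydride elimination, and acid hydrolysis unmasks the enal.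

Step 4
Reactants: 7 resorcinol
Product: 9 2,4-dihydroxybenzaldehyde, via iminium chloride 8 (not isolated)
Conditions: POCl3, DMF, MeCN, −15 °C to rt; then H2O, 50 °C
Reagents that add atoms: N,N-dimethylformamide, CN(C)C=O; water, O
Why: Vilsmeier–Haack formylation attacks C4 of resorcinol (para to one OH, ortho to the other), and hydrolysis of the iminium salt gives the salicylaldehyde that supplies ring A, O1 and C4.

Step 5
Reactants: 9 2,4-dihydroxybenzaldehyde
Product: 10 4-[(tert-butyldimethylsilyl)oxy]-2-hydroxybenzaldehyde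
Conditions: TBSCl (1.05 equiv), imidazole, CH2Cl2, 0 °C
Reagents that add atoms: tert-butyldimethylsilyl chloride, CC(C)(C)[Si](C)(C)Cl
Why: The 2-OH is hydrogen-bonded to the aldehyde, so silylation is selective for the 4-OH, and a silyl ether (unlike a benzyl ether) offers no 1,5-hydrogen to the aryl radical of step 11.

Step 6
Reactants: 10 4-[(tert-butyldimethylsilyl)oxy]-2-hydroxybenzaldehyde; 6 (E)-3-[3,4-bis(benzyloxy)phenyl]prop-2-enal
Product: 11 (2R)-2-[3,4-bis(benzyloxy)phenyl]-7-[(tert-butyldimethylsilyl)oxy]-2H-chromene-3-carbaldehyde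
Conditions: (S)-2-[diphenyl(trimethylsilyloxy)methyl]pyrrolidine (20 mol%), 2-nitrobenzoic acid (20 mol%), 4 Å MS, toluene, rt
Reagents that add atoms: none
Why: The iminium–enamine domino oxa-Michael/aldol condensation closes ring C, the phenol adding to the β-carbon face left open by the CPh2OSiMe3 group of the (S)-catalyst so that C2 is set as R.

Step 7
Reactants: 10 4-[(tert-butyldimethylsilyl)oxy]-2-hydroxybenzaldehyde; 6 (E)-3-[3,4-bis(benzyloxy)phenyl]prop-2-enal
Product: 12 (2S)-2-[3,4-bis(benzyloxy)phenyl]-7-[(tert-butyldimethylsilyl)oxy]-2H-chromene-3-carbaldehyde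
Conditions: (R)-2-[diphenyl(trimethylsilyloxy)methyl]pyrrolidine (20 mol%), 2-nitrobenzoic acid (20 mol%), 4 Å MS, toluene, rt
Reagents that add atoms: none
Why: The same domino oxa-Michael/aldol condensation with the antipodal catalyst sets C2 as S for the lower unit.

Step 8
Reactants: 12 (2S)-2-[3,4-bis(benzyloxy)phenyl]-7-[(tert-butyldimethylsilyl)oxy]-2H-chromene-3-carbaldehyde
Product: 14 (2S)-2-[3,4-bis(benzyloxy)phenyl]-7-[(tert-butyldimethylsilyl)oxy]chroman-3-one, via enol formate 13 (not isolated)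
Conditions: mCPBA (1.05 equiv), CH2Cl2, 0 °C; then MeOH, NaHCO3 (cat.), 0 °C
Reagents that add atoms: 3-chloroperbenzoic acid, OOC(=O)c1cccc(Cl)c1
Why: Baeyer–Villiger oxidation of the α-substituted cinnamaldehyde-type enal proceeds by alkenyl migration to the enol formate, and mild methanolysis releases the C3 ketone without touching C2.

Step 9
Reactants: 14 (2S)-2-[3,4-bis(benzyloxy)phenyl]-7-[(tert-butyldimethylsilyl)oxy]chroman-3-one
Product: 15 (2S,3S)-2-[3,4-bis(benzyloxy)phenyl]-7-[(tert-butyldimethylsilyl)oxy]chroman-3-ol (2,3-cis)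
Conditions: LiBH(s-Bu)3, THF, −78 °C; then H2O
Reagents that add atoms: none
Why: The bulky hydride attacks the ketone from the face opposite the C2 aryl group (substrate-controlled reduction, as in the catechin-to-epicatechin conversion), which gives the 2,3-cis alcohol with C3 as S.

Step 10
Reactants: 15 (2S,3S)-2-[3,4-bis(benzyloxy)phenyl]-7-[(tert-butyldimethylsilyl)oxy]chroman-3-ol
Product: 16 (2S,3S)-2-[3,4-bis(benzyloxy)phenyl]-7-[(tert-butyldimethylsilyl)oxy]-6-iodochroman-3-ol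
Conditions: NIS (1.05 equiv), MeCN, 0 °C, dark
Reagents that add atoms: N-iodosuccinimide, O=C1CCC(=O)N1I
Why: Electrophilic aromatic iodination takes place at C6, para to O1 and ortho to the silyloxy group, the most activated and least hindered position of the resorcinol-type ring A.

Step 11
Reactants: 16 (2S,3S)-2-[3,4-bis(benzyloxy)phenyl]-7-[(tert-butyldimethylsilyl)oxy]-6-iodochroman-3-ol; 11 (2R)-2-[3,4-bis(benzyloxy)phenyl]-7-[(tert-butyldimethylsilyl)oxy]-2H-chromene-3-carbaldehyde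
Product: 17 (2S,3S,4R)-2-[3,4-bis(benzyloxy)phenyl]-4-[(2S,3S)-2-[3,4-bis(benzyloxy)phenyl]-7-[(tert-butyldimethylsilyl)oxy]-3-hydroxychroman-6-yl]-7-[(tert-butyldimethylsilyl)oxy]chromane-3-carbaldehyde (upper ring 2,3-trans, 3,4-cis)
Conditions: 11 (5 equiv, excess recovered), (Me3Si)3SiH (1.5 equiv) and AIBN (0.3 equiv) added over 8 h, benzene, 80 °C
Reagents that add atoms: none
Why: Proposed new method: the C6 aryl radical freed from 16 by iodine abstraction with (Me3Si)3Si• adds to the β-carbon C4 of enal 11 anti to the pseudo-axial C2 aryl group (2,4-trans), and the resulting α-formyl radical takes hydrogen from the silane on the face opposite the new, bulkier C4 aryl group (CHO cis to the C4 aryl, trans to the C2 aryl); the closest known reaction type is the silane-mediated Giese (Meerwein-type) conjugate addition of aryl radicals to enals and enones.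

Step 12
Reactants: 17 (2S,3S,4R)-4-aryl-chromane-3-carbaldehyde from step 11
Product: 18 (2R,3S,4R)-2-[3,4-bis(benzyloxy)phenyl]-4-[(2S,3S)-2-[3,4-bis(benzyloxy)phenyl]-7-[(tert-butyldimethylsilyl)oxy]-3-hydroxychroman-6-yl]-7-[(tert-butyldimethylsilyl)oxy]chroman-3-yl formate
Conditions: mCPBA (1.5 equiv), CH2Cl2, 0 °C to rt
Reagents that add atoms: 3-chloroperbenzoic acid, OOC(=O)c1cccc(Cl)c1
Why: Baeyer–Villiger oxidation of the α-branched aldehyde with migration of the secondary C3 carbon turns C3–CHO into C3–OCHO with retention, so the 2,3-trans-3,4-cis arrangement is carried into the C–O bond.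

Step 13
Reactants: 18 (2R,3S,4R)-chroman-3-yl formate from step 12
Product: 20 (2R,3S,4S)-2-(3,4-dihydroxyphenyl)-4-[(2S,3S)-2-(3,4-dihydroxyphenyl)-3,7-dihydroxychroman-6-yl]chromane-3,7-diol (target), via tetra-O-benzyl tetrol 19 (not isolated)
Conditions: K2CO3 (0.3 equiv), MeOH/THF, rt; AcOH to pH 6; then H2 (1 atm), Pd(OH)2/C, MeOH/EtOAc, rt
Reagents that add atoms: none
Why: Base-catalysed methanolysis removes the formate and both aryl silyl ethers while the still benzylated catechols cannot form quinone methides (no C2 epimerisation), and hydrogenolysis over Pd(OH)2 on carbon then frees the four catechol OH groups without opening the pyran rings.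

**Compound list**

1 | catechol | Oc1ccccc1O | starting material
2 | 1,2-bis(benzyloxy)benzene | C(Oc1ccccc1OCc1ccccc1)c1ccccc1 | intermediate
3 | 4-bromo-1,2-bis(benzyloxy)benzene | Brc1ccc(OCc2ccccc2)c(OCc2ccccc2)c1 | intermediate
4 | acrolein dimethyl acetal (3,3-dimethoxyprop-1-ene) | C=CC(OC)OC | starting material
5 | (E)-1,2-bis(benzyloxy)-4-(3,3-dimethoxyprop-1-en-1-yl)benzene | COC(OC)/C=C/c1ccc(OCc2ccccc2)c(OCc2ccccc2)c1 | intermediate
6 | (E)-3-[3,4-bis(benzyloxy)phenyl]prop-2-enal | O=C/C=C/c1ccc(OCc2ccccc2)c(OCc2ccccc2)c1 | intermediate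
7 | resorcinol | Oc1cccc(O)c1 | starting material
8 | N-(2,4-dihydroxybenzylidene)-N-methylmethanaminium chloride | C[N+](C)=Cc1ccc(O)cc1O.[Cl-] | intermediate
9 | 2,4-dihydroxybenzaldehyde | O=Cc1ccc(O)cc1O | intermediate
10 | 4-[(tert-butyldimethylsilyl)oxy]-2-hydroxybenzaldehyde | O=Cc1ccc(O[Si](C)(C)C(C)(C)C)cc1O | intermediate
11 | (2R)-2-[3,4-bis(benzyloxy)phenyl]-7-[(tert-butyldimethylsilyl)oxy]-2H-chromene-3-carbaldehyde | O=CC1=Cc2ccc(O[Si](C)(C)C(C)(C)C)cc2O[C@@H]1c1ccc(OCc2ccccc2)c(OCc2ccccc2)c1 | intermediate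
12 | (2S)-2-[3,4-bis(benzyloxy)phenyl]-7-[(tert-butyldimethylsilyl)oxy]-2H-chromene-3-carbaldehyde | O=CC1=Cc2ccc(O[Si](C)(C)C(C)(C)C)cc2O[C@H]1c1ccc(OCc2ccccc2)c(OCc2ccccc2)c1 | intermediate
13 | (2S)-2-[3,4-bis(benzyloxy)phenyl]-7-[(tert-butyldimethylsilyl)oxy]-2H-chromen-3-yl formate | O=COC1=Cc2ccc(O[Si](C)(C)C(C)(C)C)cc2O[C@H]1c1ccc(OCc2ccccc2)c(OCc2ccccc2)c1 | intermediate
14 | (2S)-2-[3,4-bis(benzyloxy)phenyl]-7-[(tert-butyldimethylsilyl)oxy]chroman-3-one | O=C1Cc2ccc(O[Si](C)(C)C(C)(C)C)cc2O[C@H]1c1ccc(OCc2ccccc2)c(OCc2ccccc2)c1 | intermediate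
15 | (2S,3S)-2-[3,4-bis(benzyloxy)phenyl]-7-[(tert-butyldimethylsilyl)oxy]chroman-3-ol | O[C@H]1Cc2ccc(O[Si](C)(C)C(C)(C)C)cc2O[C@H]1c1ccc(OCc2ccccc2)c(OCc2ccccc2)c1 | intermediate
16 | (2S,3S)-2-[3,4-bis(benzyloxy)phenyl]-7-[(tert-butyldimethylsilyl)oxy]-6-iodochroman-3-ol | O[C@H]1Cc2cc(I)c(O[Si](C)(C)C(C)(C)C)cc2O[C@H]1c1ccc(OCc2ccccc2)c(OCc2ccccc2)c1 | intermediate
17 | (2S,3S,4R)-2-[3,4-bis(benzyloxy)phenyl]-4-[(2S,3S)-2-[3,4-bis(benzyloxy)phenyl]-7-[(tert-butyldimethylsilyl)oxy]-3-hydroxychroman-6-yl]-7-[(tert-butyldimethylsilyl)oxy]chromane-3-carbaldehyde | CC(C)(C)[Si](C)(C)Oc1ccc2c(c1)O[C@H](c1ccc(OCc3ccccc3)c(OCc3ccccc3)c1)[C@@H](C=O)[C@H]2c1cc2c(cc1O[Si](C)(C)C(C)(C)C)O[C@@H](c1ccc(OCc3ccccc3)c(OCc3ccccc3)c1)[C@@H](O)C2 | intermediate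
18 | (2R,3S,4R)-2-[3,4-bis(benzyloxy)phenyl]-4-[(2S,3S)-2-[3,4-bis(benzyloxy)phenyl]-7-[(tert-butyldimethylsilyl)oxy]-3-hydroxychroman-6-yl]-7-[(tert-butyldimethylsilyl)oxy]chroman-3-yl formate | CC(C)(C)[Si](C)(C)Oc1ccc2c(c1)O[C@H](c1ccc(OCc3ccccc3)c(OCc3ccccc3)c1)[C@@H](OC=O)[C@H]2c1cc2c(cc1O[Si](C)(C)C(C)(C)C)O[C@@H](c1ccc(OCc3ccccc3)c(OCc3ccccc3)c1)[C@@H](O)C2 | intermediate
19 | (2R,3S,4S)-2-[3,4-bis(benzyloxy)phenyl]-4-[(2S,3S)-2-[3,4-bis(benzyloxy)phenyl]-3,7-dihydroxychroman-6-yl]chromane-3,7-diol | Oc1ccc2c(c1)O[C@H](c1ccc(OCc3ccccc3)c(OCc3ccccc3)c1)[C@@H](O)[C@H]2c1cc2c(cc1O)O[C@@H](c1ccc(OCc3ccccc3)c(OCc3ccccc3)c1)[C@@H](O)C2 | intermediate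
20 | (2R,3S,4S)-2-(3,4-dihydroxyphenyl)-4-[(2S,3S)-2-(3,4-dihydroxyphenyl)-3,7-dihydroxychroman-6-yl]chromane-3,7-diol | Oc1ccc2c(c1)O[C@H](c1ccc(O)c(O)c1)[C@@H](O)[C@H]2c1cc2c(cc1O)O[C@@H](c1ccc(O)c(O)c1)[C@@H](O)C2 | target

**Step count and risk**

Total step count: 13. Longest linear sequence: 10 steps (1, 2, 3, 7, 8, 9, 10, 11, 12, 13).

Steps most likely to fail:

Step 11 (intermolecular aryl-radical conjugate addition). The aryl radical may be reduced by the silane before it adds to the hindered β-carbon, the α-formyl radical may ring-open by loss of the ring A phenoxyl, and the C3 epimer ratio rests on the size difference between the two flanking aryl groups. Fallback: starting from 16, a Miyaura borylation (bis(pinacolato)diboron, Pd(dppf)Cl2, KOAc, dioxane, 80 °C) gives the pinacol boronate F1, which is added 1,4 to enal 11 with [Rh(OH)(cod)]2 in dioxane/H2O at 60 °C (aryl delivered anti to the C2 aryl group); this rejoins the route at 17.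

Step 12 (Baeyer–Villiger of a hindered β-aryloxy aldehyde). Hydride migration would give the carboxylic acid in place of the formate. Fallback: starting from 17, Pinnick oxidation (NaClO2, NaH2PO4, 2-methyl-2-butene, t-BuOH/H2O) gives the carboxylic acid F2. Coupling with mCPBA by DCC in CH2Cl2 at 0 °C gives the acyl 3-chlorobenzoyl peroxide F3. Warming in MeCN brings about the carboxy-inversion rearrangement with retention at C3 to the mixed carbonic anhydride F4. The K2CO3/MeOH stage of step 13 then cleaves F4 together with the silyl ethers, and the route is rejoined at 19.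

Step 8 (Baeyer–Villiger of the enal to the flavan-3-one). The enol formate may be epoxidised by excess peracid and the ketone may epimerise at C2. Fallback: starting from 12, hydrogenation of the C3=C4 bond over Pd/C poisoned with Ph2S (H2, EtOAc, rt; hydrogen adds anti to the C2 aryl group) gives the 2,3-cis aldehyde F5. Baeyer–Villiger oxidation (mCPBA, CH2Cl2, 0 °C) gives the formate F6 with retention, and methanolysis (KHCO3, MeOH, 0 °C) rejoins the route at 15.

**Further compounds**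

F1 | step 11 | (2S,3S)-2-[3,4-bis(benzyloxy)phenyl]-7-[(tert-butyldimethylsilyl)oxy]-6-(4,4,5,5-tetramethyl-1,3,2-dioxaborolan-2-yl)chroman-3-ol | O[C@H]1Cc2cc(B3OC(C)(C)C(C)(C)O3)c(O[Si](C)(C)C(C)(C)C)cc2O[C@H]1c1ccc(OCc2ccccc2)c(OCc2ccccc2)c1
F2 | step 12 | chromane-3-carboxylic acid corresponding to aldehyde 17 (same configuration) | CC(C)(C)[Si](C)(C)Oc1ccc2c(c1)O[C@H](c1ccc(OCc3ccccc3)c(OCc3ccccc3)c1)[C@@H](C(O)=O)[C@H]2c1cc2c(cc1O[Si](C)(C)C(C)(C)C)O[C@@H](c1ccc(OCc3ccccc3)c(OCc3ccccc3)c1)[C@@H](O)C2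
F3 | step 12 | acyl 3-chlorobenzoyl peroxide of acid F2 | CC(C)(C)[Si](C)(C)Oc1ccc2c(c1)O[C@H](c1ccc(OCc3ccccc3)c(OCc3ccccc3)c1)[C@@H](C(=O)OOC(=O)c3cccc(Cl)c3)[C@H]2c1cc2c(cc1O[Si](C)(C)C(C)(C)C)O[C@@H](c1ccc(OCc3ccccc3)c(OCc3ccccc3)c1)[C@@H](O)C2
F4 | step 12 | chroman-3-yl 3-chlorobenzoyl carbonate (carboxy-inversion product, C3–O with retention) | CC(C)(C)[Si](C)(C)Oc1ccc2c(c1)O[C@H](c1ccc(OCc3ccccc3)c(OCc3ccccc3)c1)[C@@H](OC(=O)OC(=O)c3cccc(Cl)c3)[C@H]2c1cc2c(cc1O[Si](C)(C)C(C)(C)C)O[C@@H](c1ccc(OCc3ccccc3)c(OCc3ccccc3)c1)[C@@H](O)C2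
F5 | step 8 | (2R,3S)-2-[3,4-bis(benzyloxy)phenyl]-7-[(tert-butyldimethylsilyl)oxy]chromane-3-carbaldehyde (2,3-cis) | O=C[C@H]1Cc2ccc(O[Si](C)(C)C(C)(C)C)cc2O[C@H]1c1ccc(OCc2ccccc2)c(OCc2ccccc2)c1
F6 | step 8 | (2S,3S)-2-[3,4-bis(benzyloxy)phenyl]-7-[(tert-butyldimethylsilyl)oxy]chroman-3-yl formate | O=CO[C@H]1Cc2ccc(O[Si](C)(C)C(C)(C)C)cc2O[C@H]1c1ccc(OCc2ccccc2)c(OCc2ccccc2)c1
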